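## The problem

The target (15) is a (1S,4S)-1,2,3,4-tetrahydronaphthalen-1-ol (aromatic ring A, saturated ring B). Its C4 is joined by an sp3–sp2 bond to C1′ of a 4-hydroxy-5-methoxynaphthalene (rings C and D), and ring A carries a methoxy group at C5, peri to the aryl methine. Both stereocentres are benzylic, lie 1,4 across ring B with hydroxyl and naphthyl cis, and are separated by two bare methylenes. Neither can be trusted to direct the other in a stepwise build-up, so they are best created in one event. Ring B cannot be closed by Friedel–Crafts chemistry: either closure would attack ring A meta to its methoxy group while a far more nucleophilic naphthalene stands by. The sensitive features are the secondary benzylic alcohol (ionisation, dehydration, hydrogenolysis), the doubly benzylic C4–H, and the para-alkylated, electron-rich 1-naphthol, which oxidises readily once free. Because C2 and C3 bear nothing, any group that activates the formation of ring B must leave without trace. The enabling feature is that C1 (carbinol) and C4 (aryl methine) sit on the adjacent ring A carbons C8a and C4a and are bridged by C2–C3. This is the retron of a 1-hydroxy-4-aryl ortho-quinodimethane that has taken up a two-carbon dienophile, and the 1,4-cis arrangement is what a diene with both substituents on its outer positions delivers.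

## Retrosynthesis

**15 ⇒ 14.** The naphthol oxygen is the only function that needs a mask, and it is unmasked last by cutting the O–benzyl bond. A benzyl ether is preferred to a silyl ether, which is at risk under the basic steps next to a peri-methoxy group, and to a third methyl ether, which could not be cleaved selectively. The forward step asks only that neutral hydrogenolysis cleave an aryl benzyl ether faster than the C1 benzylic hydroxyl.

**14 ⇒ 13.** A phenylsulfonyl group is put back on C2 (C2–S bond). The cycloaddition below needs an electron-poor two-carbon partner, since an unactivated alkene would not intercept a short-lived dienol. A carbonyl activator would bind titanium more firmly but would leave a carbon substituent whose excision costs several steps, whereas a sulfone leaves in one. The forward step must cleave C–S reductively without expelling the neighbouring hydroxyl.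

**13 ⇒ 10 + 11 (through dienol 12).** C1–C2 and C3–C4 are cut together. The neighbouring cuts are worse. Cutting C4–C1′ leaves the 1,4-stereo problem untouched, and cutting C1–C8a or C4–C4a is the Friedel–Crafts closure already excluded. The chosen cut removes ring B and all three stereocentres of 13 at once and leads to the achiral, flat aldehyde 10 and commercial 11. The forward reaction must meet five demands:
- photoenolisation of 10 has to keep pace with energy transfer to the naphthalene;
- the dienol 12 must have hydroxyl and naphthyl on the outer positions;
- the sulfonyl group must end up on C2 and endo;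
- one face of the diene must be blocked by a chiral titanium alkoxide;
- the ligand must not add a further low-energy chromophore.

**10 ⇒ 9 ⇒ 8.** The aldehyde is introduced last by two oxidation-level changes at the benzylic carbon. A free aldehyde would survive neither radical bromination nor an organozinc reagent, so the methyl ester 8 is the carrier through the C–C coupling.

**8 ⇒ 4 + 6 (through 7).** The CH2–C1′ bond is cut. The other bond of the methylene (CH2–ring A) would need a 2-metalated 3-methoxybenzoate and a naphthylmethyl halide, about three extra steps on the naphthalene side. The chosen cut gives the benzylic bromide 6 and the aryl bromide 4. A Negishi coupling through the benzylzinc reagent 7 is preferred to a Suzuki coupling because it saves a borylation step and avoids hot aqueous base, which can lactonise 6.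

**6 ⇒ 5.** The benzylic C–Br bond is cut, leading to the catalogue ester 5. The forward reaction is a radical bromination of the only benzylic methyl group.

**4 ⇒ 3 ⇒ 2 ⇒ 1.** O–benzyl, C–Br and O–methyl are cut in that order, leading to the symmetrical diol 1. The forward order is essential. Mono-methylation breaks the symmetry. Bromination is done while one oxygen is still a free hydroxyl, so the ring that will carry the link is the more activated and the para position C4 is addressed. Benzylation comes last.

## Roads not taken

Alternative 1: The naphthalene is made last, by cutting C1′–C8a′ and C4′–C4a′ of ring C.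
- Forward step: the 2-substituted furan A1 (the furan sits on C4 of a preformed tetralin whose C1 is masked as a dioxolane) would take up the pinacolboryl-benzyne A2 to give the oxygen-bridged adduct A3. Acid would open the bridge at its fully substituted bridgehead and place the hydroxyl on C4′; the boron on C5′ would be turned into the methoxy group.
- Merits: the step is thermal, aryne–furan cycloadditions are dependable, and both bridge diastereomers converge on one naphthol. No low-lying naphthalene triplet exists when the key bonds form, which is a real advantage over the photochemical plan.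
- Weak points: A1 must already hold the C4 stereocentre, so the tetralin has to be made enantioselectively by other means, and the meta-to-methoxy closure problem returns in its preparation. The aryne must add with boron next to the unsubstituted bridgehead. Turning C–B into OMe while a second naphthol oxygen is unveiled costs extra steps. C1 is left as a ketone whose reduction must be steered cis by a reagent, because 1,4-induction from C4 is weak.
- Comparison: this road is safer in its key step but longer, and it solves the two stereocentres in two separate operations. The adopted plan answers with one step that builds ring B and both centres from an achiral aldehyde.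

Alternative 2: Ring A is made last, by cutting C4a–C8a, C5–C6 and C7–C8.
- Forward step: the tethered diyne A4 (a methoxyalkyne and a terminal alkyne linked by the C4–C3–C2–C1 chain that already carries the naphthyl and silyloxy stereocentres) would cyclotrimerise with acetylene A5 on [Rh(cod)2]BF4/BINAP to give A6, the bis-silyl ether of 15.
- Merits: the methoxy group is placed by the tether with no regiochemical question. The key step creates no stereocentre and cannot erode one, no activating group has to be removed, and A6 is one deprotection from the target. In predictability of the ring-forming event this road is better than the adopted one.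
- Weak points: every difficulty moves into A4. Two stereocentres on an open chain need two independent asymmetric steps. The C4 centre is at once propargylic and benzylic to an electron-rich naphthalene, so it risks racemisation or alkyne–allene isomerisation under the basic conditions that make an ynol ether. The ynol ether is acid-sensitive, and the linear sequence would be roughly twice as long.
- Comparison: against the cleaner key step of this road the adopted plan sets a much shorter route (seven steps to an achiral precursor) and the creation of ring B and both stereocentres at once. The price is a traceless sulfone and an untested photochemical substrate.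

Alternative 3: Ring B is closed from the arene side, by cutting C1–C8a and C4–C4a.
- Forward step: 3-methoxybenzyne A8 would add across the furan ring of A7 (one cross-coupling away from bromide 4) to give the oxygen-bridged dihydronaphthalene A9. Hydrogenation of C2=C3, reductive cleavage of the tertiary, doubly benzylic C4–O bond and debenzylation would then lead to 15.
- Merits: this is the shortest road in step count, it is thermal, it leaves no activating group behind, and the bridge oxygen becomes the C1 hydroxyl directly. In brevity it beats the adopted plan.
- Weak points: A9 is formed racemic and no general enantioselective aryne–furan cycloaddition is at hand, so a resolution would be needed. The required regioisomer puts the aryne methoxy group next to the bridgehead that bears the bulky naphthyl, which is electronically reasonable but sterically opposed, so a mixture is to be expected. The cis relationship survives only if hydrogen is delivered to C4 with inversion; retention or a planar doubly benzylic cation would give the trans isomer or mixtures.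
- Comparison: the adopted plan is a few steps longer and depends on photochemistry. It sets against this absolute stereocontrol by a ligand and a relative configuration that follows from orbital symmetry, not from the course of a C–O hydrogenolysis.

Key step: step 8

Assumption: a TADDOL ligand is taken to deliver the (1R,2S,4S) adduct 13 with useful selectivity, the face of the dienol being chosen by the ligand enantiomer.
Assumption: ester 5 is taken as a catalogue compound.

## Route

Step 1
Reactants: 1 naphthalene-1,8-diol
Product: 2 8-methoxynaphthalen-1-ol
Conditions: MeI (1.05 equiv), K2CO3, acetone, reflux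
Reagents that add atoms: iodomethane, CI
Why: Williamson etherification; the mono-anion of 1 is stabilised by the peri hydrogen bond and forms under carbonate, whereas the remaining hydroxyl of 2 is hydrogen-bonded to the new methoxy oxygen and far less acidic, so alkylation should stop at the mono-ether.

Step 2
Reactants: 2 8-methoxynaphthalen-1-ol
Product: 3 4-bromo-8-methoxynaphthalen-1-ol
Conditions: NBS (1.0 equiv), MeCN, −20 to 0 °C, dark
Reagents that add atoms: N-bromosuccinimide, O=C1CCC(=O)N1Br
Why: Electrophilic aromatic bromination; the free hydroxyl is the strongest donor and directs to its para α-position C4, the methoxy-bearing ring being less activated, and a polar solvent without amine additive favours para over ortho attack.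

Step 3
Reactants: 3 4-bromo-8-methoxynaphthalen-1-ol
Product: 4 1-(benzyloxy)-4-bromo-8-methoxynaphthalene
Conditions: BnBr, K2CO3, DMF, 60 °C
Reagents that add atoms: benzyl bromide, BrCc1ccccc1
Why: Williamson etherification of the hindered, hydrogen-bonded naphthol; the benzyl ether should survive organozinc, hydride, irradiation and amalgam and leave at the end by neutral hydrogenolysis.

Step 4
Reactants: 5 methyl 3-methoxy-2-methylbenzoate
Product: 6 methyl 2-(bromomethyl)-3-methoxybenzoate
Conditions: NBS (1.05 equiv), AIBN (cat.), PhCF3, 80 °C
Reagents that add atoms: N-bromosuccinimide, O=C1CCC(=O)N1Br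
Why: Wohl–Ziegler radical bromination of the only benzylic methyl group; the non-polar medium and the radical initiator keep NBS from brominating the anisole ring, and the stoichiometry limits the reaction to mono-bromination.

Step 5
Reactants: 6 methyl 2-(bromomethyl)-3-methoxybenzoate; 4 1-(benzyloxy)-4-bromo-8-methoxynaphthalene
Product: 8 methyl 2-{[4-(benzyloxy)-5-methoxynaphthalen-1-yl]methyl}-3-methoxybenzoate, via benzylzinc bromide 7 (not isolated)
Conditions: Zn dust, LiCl, THF, 0 °C to rt; then 4, Pd(OAc)2 (2 mol%), SPhos (4 mol%), THF, 50 °C
Reagents that add atoms: none
Why: Negishi sp3–sp2 cross-coupling; zinc inserts into the benzylic C–Br bond in the presence of LiCl without touching the ester, and the zerovalent palladium–SPhos catalyst formed in situ should add oxidatively to the electron-rich, peri-hindered bromide 4, transmetalate with 7 and eliminate reductively, a benzylic zinc reagent having no β-hydrogen to lose.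

Step 6
Reactants: 8 methyl 2-{[4-(benzyloxy)-5-methoxynaphthalen-1-yl]methyl}-3-methoxybenzoate
Product: 9 (2-{[4-(benzyloxy)-5-methoxynaphthalen-1-yl]methyl}-3-methoxyphenyl)methanol
Conditions: iBu2AlH (2.5 equiv), CH2Cl2, −78 to 0 °C; aq. potassium sodium tartrate
Reagents that add atoms: none
Why: Hydride reduction of the ester to the primary benzylic alcohol; aryl ethers and the diarylmethane are inert to iBu2AlH at this temperature.

Step 7
Reactants: 9 (2-{[4-(benzyloxy)-5-methoxynaphthalen-1-yl]methyl}-3-methoxyphenyl)methanol
Product: 10 2-{[4-(benzyloxy)-5-methoxynaphthalen-1-yl]methyl}-3-methoxybenzaldehyde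
Conditions: MnO2 (activated, excess), CH2Cl2, rt, dark
Reagents that add atoms: none
Why: Manganese dioxide oxidation, selective for benzylic alcohols, should stop at the aldehyde and leave the doubly benzylic methylene and the ethers untouched.

Step 8
Reactants: 10 2-{[4-(benzyloxy)-5-methoxynaphthalen-1-yl]methyl}-3-methoxybenzaldehyde; 11 phenyl vinyl sulfone
Product: 13 (1R,2S,4S)-4-[4-(benzyloxy)-5-methoxynaphthalen-1-yl]-5-methoxy-2-(phenylsulfonyl)-1,2,3,4-tetrahydronaphthalen-1-ol, via titanium-bound out-out dienol 12 (not isolated)
Conditions: Ti(OiPr)4 (2 equiv), TADDOL (tetraphenyl, 1.2 equiv, using the enantiomer that gives 13), 11 (3 equiv), degassed PhMe, 365 nm LED, rt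
Reagents that add atoms: none
Why: Proposed new method: the closest known reaction type is the Ti(OiPr)4/TADDOL-promoted enantioselective photoenolization/Diels–Alder reaction of 2-alkylbenzaldehydes with enones, extended here to a diarylmethane donor that carries a naphthalene and to a sulfone dienophile. Excitation of the aldehyde n,π* band at 365 nm, where the dialkoxynaphthalene hardly absorbs, is followed by 1,5-hydrogen transfer from the doubly benzylic CH2 to the carbonyl oxygen; the hydroxy-inside isomer returns to 10 by the reverse shift, so only the out,out dienol 12 accumulates and is held on tetravalent titanium as its alkoxide. Ring B closes by an intermolecular, concerted, suprafacial [4+2] cycloaddition of 12 with 11 that forms C1–C2 and C3–C4. The regiochemistry (sulfonyl on C2, next to the carbinol) follows from the larger HOMO coefficient at the arylmethylidene terminus remote from the oxygen donor, which pairs with the β-carbon of 11, and from binding of a sulfonyl oxygen to the same titanium centre. The 1,4-cis relationship of the C1 hydroxyl and the C4 naphthyl is fixed by the out,out geometry of 12, in which the naphthyl takes the outer side where it can twist against the C5 methoxy group instead of clashing with the enol carbon, and the C2 sulfonyl group becomes cis to both through the endo, titanium-bridged transition state. The absolute configuration at C1 and C4, and with it C2, is set by the C2-symmetric TADDOLate, which blocks one face of the bound dienol. The step therefore needs regio-, endo- and facial selectivity together, secured respectively by the oxygen donor, the sulfonyl–titanium contact and the chiral ligand, while the easy abstraction of the doubly benzylic hydrogen must keep photoenolisation ahead of triplet energy transfer to the lower-lying naphthalene triplet, a loss that costs photons but should not divert material when oxygen is excluded.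

Step 9
Reactants: 13 (1R,2S,4S)-4-[4-(benzyloxy)-5-methoxynaphthalen-1-yl]-5-methoxy-2-(phenylsulfonyl)-1,2,3,4-tetrahydronaphthalen-1-ol
Product: 14 (1S,4S)-4-[4-(benzyloxy)-5-methoxynaphthalen-1-yl]-5-methoxy-1,2,3,4-tetrahydronaphthalen-1-ol
Conditions: Na(Hg) (6% Na), Na2HPO4, MeOH/THF, −20 °C
Reagents that add atoms: none
Why: Reductive desulfonylation by single-electron transfer; the sulfone radical anion fragments to sulfinate and a C2 radical that is reduced and protonated by methanol, while the phosphate buffer and the poor leaving ability of a free hydroxyl should suppress Julia-type β-elimination. C1 and C4 are not involved, so the cis (1S,4S) configuration is kept (the C1 descriptor changes from R to S only because the sulfur substituent is gone).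

Step 10
Reactants: 14 (1S,4S)-4-[4-(benzyloxy)-5-methoxynaphthalen-1-yl]-5-methoxy-1,2,3,4-tetrahydronaphthalen-1-ol
Product: 15 (1S,4S)-4-(4-hydroxy-5-methoxynaphthalen-1-yl)-5-methoxy-1,2,3,4-tetrahydronaphthalen-1-ol
Conditions: H2 (1 atm), Pd/C (10%), EtOAc, rt, stopped at full conversion
Reagents that add atoms: none
Why: Catalytic hydrogenolysis of the aryl benzyl ether under neutral conditions, where O–benzyl cleavage should be faster than loss of the C1 benzylic hydroxyl; no stereocentre is touched.

## Compound list

```
1 | naphthalene-1,8-diol | Oc1cccc2cccc(O)c12 | starting material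
2 | 8-methoxynaphthalen-1-ol | COc1cccc2cccc(O)c12 | intermediate
3 | 4-bromo-8-methoxynaphthalen-1-ol | COc1cccc2c(Br)ccc(O)c12 | intermediate
4 | 1-(benzyloxy)-4-bromo-8-methoxynaphthalene | COc1cccc2c(Br)ccc(OCc3ccccc3)c12 | intermediate
5 | methyl 3-methoxy-2-methylbenzoate | COC(=O)c1cccc(OC)c1C | starting material
6 | methyl 2-(bromomethyl)-3-methoxybenzoate | COC(=O)c1cccc(OC)c1CBr | intermediate
7 | [2-methoxy-6-(methoxycarbonyl)benzyl]zinc bromide | COC(=O)c1cccc(OC)c1C[Zn]Br | intermediate (not isolated)
8 | methyl 2-{[4-(benzyloxy)-5-methoxynaphthalen-1-yl]methyl}-3-methoxybenzoate | COC(=O)c1cccc(OC)c1Cc1ccc(OCc2ccccc2)c2c(OC)cccc12 | intermediate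
9 | (2-{[4-(benzyloxy)-5-methoxynaphthalen-1-yl]methyl}-3-methoxyphenyl)methanol | COc1cccc(CO)c1Cc1ccc(OCc2ccccc2)c2c(OC)cccc12 | intermediate
10 | 2-{[4-(benzyloxy)-5-methoxynaphthalen-1-yl]methyl}-3-methoxybenzaldehyde | COc1cccc(C=O)c1Cc1ccc(OCc2ccccc2)c2c(OC)cccc12 | intermediate
11 | phenyl vinyl sulfone | C=CS(=O)(=O)c1ccccc1 | starting material
12 | out,out dienol, (E)-{(6Z)-6-[(4-benzyloxy-5-methoxynaphthalen-1-yl)methylidene]-5-methoxycyclohexa-2,4-dien-1-ylidene}methanol, bound to titanium through oxygen (Z by sequence rule at the arylmethylidene carbon only because of the ring methoxy group) | O/C=C1/C(=C/c2ccc(OCc3ccccc3)c3c(OC)cccc23)C(OC)=CC=C1 | intermediate (not isolated)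
13 | (1R,2S,4S)-4-[4-(benzyloxy)-5-methoxynaphthalen-1-yl]-5-methoxy-2-(phenylsulfonyl)-1,2,3,4-tetrahydronaphthalen-1-ol (all-cis) | COc1cccc2c1[C@H](c1ccc(OCc4ccccc4)c3c(OC)cccc13)C[C@H](S(=O)(=O)c1ccccc1)[C@@H]2O | intermediate
14 | (1S,4S)-4-[4-(benzyloxy)-5-methoxynaphthalen-1-yl]-5-methoxy-1,2,3,4-tetrahydronaphthalen-1-ol | COc1cccc2c1[C@H](c1ccc(OCc4ccccc4)c3c(OC)cccc13)CC[C@@H]2O | intermediate
15 | (1S,4S)-4-(4-hydroxy-5-methoxynaphthalen-1-yl)-5-methoxy-1,2,3,4-tetrahydronaphthalen-1-ol | COc1cccc2c1[C@H](c1ccc(O)c3c(OC)cccc13)CC[C@@H]2O | target
```

## Step count and least certain steps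

Total step count: 10. Longest linear sequence: 9 steps (steps 1, 2, 3, 5, 6, 7, 8, 9 and 10, counted from diol 1); the branch from ester 5 joins at step 5.

**Step 8 (key step, flagged as beyond known scope).** Three processes are most likely to go wrong:
- triplet energy transfer from the excited aldehyde to the naphthalene may outrun hydrogen transfer, so that conversion stalls;
- facial discrimination may be weak because a sulfone binds titanium less firmly than a carbonyl dienophile;
- the out,out geometry may erode under the pressure of the C5 methoxy group.

The fallback uses known thermal chemistry and forms the same two bonds, setting out from ester 8 and sulfone 11. Deprotonation of the doubly benzylic methylene of 8 with LDA in THF at −78 °C, Michael addition to 11 and Dieckmann-type closure of the α-sulfonyl carbanion onto the ester (a Staunton–Weinreb-type toluate annulation) would give racemic 4-[4-(benzyloxy)-5-methoxynaphthalen-1-yl]-5-methoxy-2-(phenylsulfonyl)-3,4-dihydronaphthalen-1(2H)-one F1. Al(Hg) in wet THF would remove the sulfonyl group to give racemic 4-[4-(benzyloxy)-5-methoxynaphthalen-1-yl]-5-methoxy-3,4-dihydronaphthalen-1(2H)-one F2. Corey–Bakshi–Shibata reduction with (R)-2-methyl-oxazaborolidine and BH3·SMe2 would set C1 as S under reagent control in both enantiomers of the ketone. The products are 14 and its trans diastereomer (1S,4R)-4-[4-(benzyloxy)-5-methoxynaphthalen-1-yl]-5-methoxy-1,2,3,4-tetrahydronaphthalen-1-ol F3, which are separated by chromatography. At most half of the material reaches 14, where the route is rejoined.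

**Step 9.** Two processes are most likely: loss of the hydroxyl together with the sulfonyl group (Julia-type elimination to a 1,2-dihydronaphthalene), and base-induced retro-addition at the alkoxide stage, because the C2 carbanion or radical sits next to a benzylic C–O bond. The fallback sets out from 13. Dess–Martin oxidation would give (4S)-4-[4-(benzyloxy)-5-methoxynaphthalen-1-yl]-5-methoxy-2-(phenylsulfonyl)-3,4-dihydronaphthalen-1(2H)-one F4. Its β-keto sulfone is cleaved easily by Al(Hg) or SmI2 to (S)-4-[4-(benzyloxy)-5-methoxynaphthalen-1-yl]-5-methoxy-3,4-dihydronaphthalen-1(2H)-one F5. Corey–Bakshi–Shibata reduction with the (R)-oxazaborolidine then restores the (1S) carbinol cis to the naphthyl group and rejoins the route at 14.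

**Step 10.** The most likely failure is over-reduction, with hydrogenolysis of the C1 benzylic C–O bond alongside the benzyl ether. The fallback changes the order of the endgame and sets out from 13, in which the C1–O bond is deactivated by the neighbouring sulfonyl group. Hydrogenolysis there would give (1R,2S,4S)-4-(4-hydroxy-5-methoxynaphthalen-1-yl)-5-methoxy-2-(phenylsulfonyl)-1,2,3,4-tetrahydronaphthalen-1-ol F6. Buffered Na(Hg) desulfonylation of F6 then leads directly to 15.

**Step 5.** The most likely failures are Wurtz-type homocoupling during zinc insertion and slow oxidative addition to the hindered, electron-rich bromide. The fallback exchanges the organometallic partner and sets out from 4. Miyaura borylation (B2pin2, Pd(dppf)Cl2, KOAc, dioxane, 90 °C) would give 2-[4-(benzyloxy)-5-methoxynaphthalen-1-yl]-4,4,5,5-tetramethyl-1,3,2-dioxaborolane F7. Suzuki–Miyaura coupling of F7 with bromide 6 (Pd(PPh3)4, Na2CO3, DME/H2O, 80 °C) returns to the route at 8.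

**Step 2.** The most likely failure is competing ortho-bromination or double bromination of the free naphthol. The fallback sets out from diol 1 and replaces phenol-directed by ether-directed bromination.
- Mono-benzylation (BnBr, K2CO3, acetone) would give 8-(benzyloxy)naphthalen-1-ol F8.
- Acetylation (Ac2O, pyridine) would give 8-(benzyloxy)naphthalen-1-yl acetate F9, in which the acetoxy ring is switched off.
- NBS in MeCN would then brominate only para to the benzyloxy group, giving 8-(benzyloxy)-5-bromonaphthalen-1-yl acetate F10.
- Methanolysis (K2CO3, MeOH) would give 8-(benzyloxy)-5-bromonaphthalen-1-ol F11.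
- Methylation (MeI, K2CO3) returns to the route at 4.

## Further compounds

```
F1 | step 8 | racemic 4-[4-(benzyloxy)-5-methoxynaphthalen-1-yl]-5-methoxy-2-(phenylsulfonyl)-3,4-dihydronaphthalen-1(2H)-one | COc1cccc2c1C(c1ccc(OCc4ccccc4)c3c(OC)cccc13)CC(S(=O)(=O)c1ccccc1)C2=O
F2 | step 8 | racemic 4-[4-(benzyloxy)-5-methoxynaphthalen-1-yl]-5-methoxy-3,4-dihydronaphthalen-1(2H)-one | COc1cccc2c1C(c1ccc(OCc4ccccc4)c3c(OC)cccc13)CCC2=O
F3 | step 8 | (1S,4R)-4-[4-(benzyloxy)-5-methoxynaphthalen-1-yl]-5-methoxy-1,2,3,4-tetrahydronaphthalen-1-ol | COc1cccc2c1[C@@H](c1ccc(OCc4ccccc4)c3c(OC)cccc13)CC[C@@H]2O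
F4 | step 9 | (4S)-4-[4-(benzyloxy)-5-methoxynaphthalen-1-yl]-5-methoxy-2-(phenylsulfonyl)-3,4-dihydronaphthalen-1(2H)-one (C2 epimers) | COc1cccc2c1[C@H](c1ccc(OCc4ccccc4)c3c(OC)cccc13)CC(S(=O)(=O)c1ccccc1)C2=O
F5 | step 9 | (S)-4-[4-(benzyloxy)-5-methoxynaphthalen-1-yl]-5-methoxy-3,4-dihydronaphthalen-1(2H)-one | COc1cccc2c1[C@H](c1ccc(OCc4ccccc4)c3c(OC)cccc13)CCC2=O
F6 | step 10 | (1R,2S,4S)-4-(4-hydroxy-5-methoxynaphthalen-1-yl)-5-methoxy-2-(phenylsulfonyl)-1,2,3,4-tetrahydronaphthalen-1-ol | COc1cccc2c1[C@H](c1ccc(O)c3c(OC)cccc13)C[C@H](S(=O)(=O)c1ccccc1)[C@@H]2O
F7 | step 5 | 2-[4-(benzyloxy)-5-methoxynaphthalen-1-yl]-4,4,5,5-tetramethyl-1,3,2-dioxaborolane | COc1cccc2c(B3OC(C)(C)C(C)(C)O3)ccc(OCc3ccccc3)c12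
F8 | step 2 | 8-(benzyloxy)naphthalen-1-ol | Oc1cccc2cccc(OCc3ccccc3)c12
F9 | step 2 | 8-(benzyloxy)naphthalen-1-yl acetate | CC(=O)Oc1cccc2cccc(OCc3ccccc3)c12
F10 | step 2 | 8-(benzyloxy)-5-bromonaphthalen-1-yl acetate | CC(=O)Oc1cccc2c(Br)ccc(OCc3ccccc3)c12
F11 | step 2 | 8-(benzyloxy)-5-bromonaphthalen-1-ol | Oc1cccc2c(Br)ccc(OCc3ccccc3)c12
A1 | alternative 1 | 2-[4,4-(ethylenedioxy)-8-methoxy-1,2,3,4-tetrahydronaphthalen-1-yl]furan, furyl-bearing carbon configured as C4 of 15 | COc1cccc2c1[C@H](c1ccco1)CCC21OCCO1
A2 | alternative 1 | 3-(4,4,5,5-tetramethyl-1,3,2-dioxaborolan-2-yl)benzyne | CC1(C)OB(OC1(C)C)C1=CC=CC#C1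
A3 | alternative 1 | 5-(pinacolboryl)-1-tetralinyl-1,4-epoxy-1,4-dihydronaphthalene adduct (one bridge diastereomer) | COc1cccc2c1[C@H]([C@@]13C=C[C@@H](O1)c1c(B4OC(C)(C)C(C)(C)O4)cccc13)CCC21OCCO1
A4 | alternative 2 | 8-methoxy-6-[4-(tert-butyldimethylsilyloxy)-5-methoxynaphthalen-1-yl]-3-(tert-butyldimethylsilyloxy)octa-1,7-diyne, stereocentres configured as C4 and C1 of 15 | COC#C[C@H](c1ccc(O[Si](C)(C)C(C)(C)C)c2c(OC)cccc12)CC[C@H](O[Si](C)(C)C(C)(C)C)C#C
A5 | alternative 2 | acetylene | C#C
A6 | alternative 2 | bis(tert-butyldimethylsilyl) ether of 15 | COc1cccc2c1[C@H](c1ccc(O[Si](C)(C)C(C)(C)C)c3c(OC)cccc13)CC[C@@H]2O[Si](C)(C)C(C)(C)C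
A7 | alternative 3 | 2-[4-(benzyloxy)-5-methoxynaphthalen-1-yl]furan | COc1cccc2c(-c3ccco3)ccc(OCc3ccccc3)c12
A8 | alternative 3 | 3-methoxybenzyne | COC1=CC=CC#C1
A9 | alternative 3 | 1-[4-(benzyloxy)-5-methoxynaphthalen-1-yl]-8-methoxy-1,4-epoxy-1,4-dihydronaphthalene (formed racemic; the enantiomer leading to 15 is drawn) | COc1cccc2c1[C@@]3(c1ccc(OCc4ccccc4)c5c(OC)cccc15)C=C[C@@H]2O3
```
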